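## Structural features

The target is a flavone (rings A, C and B) whose C3 and C2' are tied together by a CH2–CH(–O–) bridge, so that a seven-membered dihydrooxepine (ring D) is fused to the pyranone across C2–C3 and to ring B across C1'–C2'. The only stereocentre is the oxepine carbon bonded to the ring oxygen; it is R, carries a 2-hydroxypropan-2-yl group and has no stereogenic neighbour, its flanks being the C3 methylene and a quaternary carbinol carbon. Ring A is substituted at every position except C8: a 5-OH chelated to the C4 carbonyl, a 6-[(E)-3-methylbut-1-enyl] group wedged between that OH and the 7-OMe group; ring B carries a free 4'-OH. Fragile groups are the electron-rich styrene-type alkene (acid, hydride-abstracting oxidants, BH3, hydrogenation, light), the tertiary alcohol (strong acid), the pyranone (hard nucleophiles, hydroxide) and the two phenols. The real difficulties are the regiodefined contiguous pattern of ring A, the vicinal carbon substitution of C2 and C3, the seven-membered aryl alkyl ether at a hindered secondary carbinol, and an isolated stereocentre that only a reagent can set. The key step uses the fact that in a ring A chromone unsubstituted at C2 and C3 these two carbons are the β- and α-carbon of an enone: C2 accepts the ring B aryl nucleophile, and the enolate so formed delivers C3 to the carbon electrophile that becomes the ring D methylene.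

## Logic of the disconnections

23 ⇒ 22. No skeletal bond is cut; the O5–H and O4'–H bonds are traced back to O–CH2OCH3 acetals. Free phenols cannot pass through the organometallic and strong-base steps. The gain is an endgame that is one mild unmasking. The demand is acid mild enough for the alkene and the tertiary alcohol.

22 ⇒ 21. The O–C2' bond of ring D is cut. It is the one ring D bond that can be made without touching the stereocentre, and C2' is ortho to C2 of the pyranone, which activates a 2'-fluoride for addition–elimination. The gain is an open diol side chain on a flavone. The demand is that the secondary alkoxide closes a seven-membered ring onto a fluoride activated only through the pyranone, faster than base harms the pyranone.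

21 ⇒ 20 ⇒ 19. The O–Si bond and then the C–H bond of the carbinol carbon are traced back, so the stereocentre becomes a ketone. Its two flanks (CH2 and a quaternary silyloxy carbon) differ sharply in size, which suits reagent control. The gain is an achiral precursor. The demand is high facial selectivity without hydroboration of the alkene or reduction of the pyranone carbonyl, hence catecholborane and not BH3. The silyl group is removed before ring closure so that it cannot migrate onto the secondary alkoxide.

19 ⇒ 18. The C2=C3 π bond is removed. A saturated C2–C3 unit is what a double addition to an enone delivers. The gain is that both carbons become addressable as β- and α-carbon. The demand is a dehydrogenation that spares the allylic C–H of the electron-rich styrene, hence a pentavalent iodine reagent and not a quinone.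

18 ⇒ 10 + 13 + 16. The bonds C2–C1' and C3–CH2 are cut. This gives three pieces of similar size, each two to six steps from commercial material. The demand is conjugate (not carbonyl) addition of the aryl group, and C-alkylation of the enolate before it opens by loss of the ring phenoxide.

10 ⇒ 7. The pyranone bonds O1–C2 and C2–C3 are cut, C2 coming from a one-carbon amide acetal. The oxygen that closes the ring must be the only free one, so it is masked as a tetrahydropyranyl acetal that is removed selectively beside the O5 methoxymethyl acetal. The gain is an aryl methyl ketone. The demand is that the O5 acetal survives, since it alone fixes which oxygen becomes O1.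

7 ⇒ 5. The C4–C4a bond is cut. C4a lies between two acetal oxygens, the best site for directed metalation. A carbamate would direct as well, but its later removal from an ortho-acyl aryl carbamate needs hot hydroxide and invites carbamoyl transfer to the ketone enolate, so an acetal is used instead. The demand is lithiation at this site only and no attack on the styrene.

5 ⇒ 4 ⇒ 3 ⇒ 2 ⇒ 1. The alkene is traced to a benzylic alcohol, and the bond between the benzylic carbon and the isobutyl CH2 is cut; the two O-protecting bonds follow. The aldehyde carbon of 1 already sits between the oxygens that become O5 and the 7-OMe oxygen, so the ring A pattern is fixed from the start. The chelated 2-OH and the free 4-OH of 1 differ in reactivity, so they can be protected differently. The demand is the E-alkene, met by an elimination under product-stability control.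

13 ⇒ 12 ⇒ 11. The C–Mg bond is traced to C–Br and the acetal to the phenol. The demand is exchange at low temperature so that the ortho-fluoro aryl metal does not lose metal fluoride.

16 ⇒ 15 ⇒ 14. The C–Br bond is traced to a silyl enol ether and both Si–O bonds to the hydroxy ketone. The ketone can enolise only toward its methyl group, so bromination is regiospecific.

## Other disconnections considered

Alternative 1: Ring A is cut at four bonds, C8–C8a, C7–C8, C5–C6 and C4a–C5. This leaves the diazoketone A1 (rings B, C and D complete, R-configured, both alcohols as methoxymethyl ethers, a diazoacetyl group on the pyranone carbon next to O1) and the methoxy enyne A2. Forward, irradiation of A1 with A2 would trigger Wolff rearrangement, ketene–alkyne (2+2) addition, 4π opening, 6π closure and tautomerisation (Danheiser benzannulation) to give A3 with the 5-OH already free; acid would then take A3 to 23.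
- In its favour: the polarity of the ynol ether dictates the ring A pattern, so the alkenyl group lands between OH and OMe without any directed metalation, and four bonds and a ring form in one operation near the end.
- Against it here: A1 must already contain the stereocentre and the ring D ether, so those problems are only moved into a longer synthesis of a pyranone that also bears a diazoacetyl group. The 6π closure must engage the electron-poor C=C bond of a vinylogous ester, A2 is a conjugated ynol ether of low stability, and the light needed can isomerise the E-alkene of A2 and A3.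
- Comparison: on regiocontrol of ring A and on freedom from a peri protecting group the alternative is the better. Mechanistically both rest on known reaction types; the cascade is longer and photochemical, while the chosen coupling has the enolate-lifetime problem. On step economy the alternative forms more bonds in its key step but needs a clearly longer route to A1, so the chosen plan should be shorter overall.

Alternative 2: C2 is excised as carbon monoxide; the bonds C1'–C2 and C2–C3 are cut, giving the open-chain bromo ketone A4 in which the aryl ether and the stereocentre are already present. Forward, Pd(dba)2 (zerovalent palladium) with Xantphos under CO and base would effect oxidative addition into C–Br, CO insertion and intramolecular C-acylation of the ring A ketone enolate, closing ring D as the cyclic 1,3-diketone A5; dehydrative closure of O1–C2 would then give 22.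
- In its favour: the ether is made early on simple, strongly activated partners; there is no dehydrogenation and no transient flavanone centre; the diketone-to-pyranone closure is the classical flavone endgame.
- Against it here: a seven-membered ring must form by C-acylation of the enolate of a di-ortho-substituted aryl ketone. This competes with direct α-arylation without CO (six-membered ring), O-acylation, and capture of the acyl–metal bond by the free C8a phenoxide or the tertiary alcohol. A4 also needs a chiral four-carbon chain on ring A, which costs steps.
- Comparison: on the ether closure and on avoiding an oxidation step the alternative is the better. On stereocontrol it is the equal (reagent control in both). On chemoselectivity of the key step the chosen plan is judged safer because it has fewer competing pathways. On step count the two are about equal, the chosen plan being more convergent.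

Alternative 3: The pyranone is cut at O1–C8a, C4–C4a and O1–C2, giving the ortho-silyl aryl triflate A6 as ring A aryne precursor and the β-chloro acrylic acid A7, which holds rings B and D and the stereocentre. Forward, CsF would induce 1,2-elimination of A6; the carboxylate oxygen of A7 would add at C8a (away from the C5 alkoxy group), the acyl group would shift from oxygen to C4a, and the freed phenolic oxygen would displace the vinylic chloride, closing ring C to A8. Removal of three methoxymethyl groups would give 23.
- In its favour: three bonds and the pyranone form in one flask under mild fluoride conditions, two large halves are joined convergently, no redox adjustment is needed, the 5-alkoxy group directs the addition, and the ring D ether is made on a small benzoxepine.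
- Against it here: A6 is a pentasubstituted arene needing a long synthesis, and its styrene unit can itself react with arynes. Protonation can intercept the sequence before the acyl shift. A7 is a sensitive vinylogous acid chloride. The tertiary methoxymethyl ether makes the last deprotection harsher.
- Comparison: on convergence and bonds formed per step the alternative is the better, and on early formation of ring D it is the equal or better. Its total step count is expected to be higher because both halves are long, whereas the chosen plan needs three short precursors. Both key steps depend on a short-lived reactive intermediate (aryne versus enolate), so neither is clearly safer.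

Key step: step 11

Remark on the chemistry: the tetrahydropyranyl acetal carbon is racemic, so 2, 3 and 5 to 8 are racemates and 4 is a diastereomer mixture; 17 and 18 are racemic (18 as C2/C3 diastereomers); none of these centres survives into 19.
Remark on the chemistry: the key step creates two transient stereocentres (C2 and C3 of 18); the aryl magnesium reagent 13 is the chloride because it is made by exchange with i-PrMgCl·LiCl.

## Route

Step 1
Reactants: 1 2,4-dihydroxy-6-methoxybenzaldehyde
Product: 2 2-hydroxy-6-methoxy-4-(tetrahydro-2H-pyran-2-yloxy)benzaldehyde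
Conditions: 3,4-dihydro-2H-pyran, pyridinium p-toluenesulfonate (cat.), CH2Cl2, 25 °C
Reagents that add atoms: 3,4-dihydro-2H-pyran, C1=COCCC1
Why: Acid-catalysed acetalisation (tetrahydropyranylation); the 2-OH is locked in a hydrogen bond to the aldehyde and is far less nucleophilic, so only the 4-OH should react.

Step 2
Reactants: 2 2-hydroxy-6-methoxy-4-(tetrahydro-2H-pyran-2-yloxy)benzaldehyde
Product: 3 2-methoxy-6-(methoxymethoxy)-4-(tetrahydro-2H-pyran-2-yloxy)benzaldehyde
Conditions: MOMCl, i-Pr2NEt, CH2Cl2, 0 → 40 °C
Reagents that add atoms: chloromethyl methyl ether, COCCl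
Why: Williamson-type O-alkylation of the chelated phenol by the very reactive chloromethyl ether; the basic medium leaves the tetrahydropyranyl acetal untouched.

Step 3
Reactants: 3 2-methoxy-6-(methoxymethoxy)-4-(tetrahydro-2H-pyran-2-yloxy)benzaldehyde
Product: 4 1-[2-methoxy-6-(methoxymethoxy)-4-(tetrahydro-2H-pyran-2-yloxy)phenyl]-3-methylbutan-1-ol
Conditions: i-BuMgBr, THF, −78 → 0 °C; aq. NH4Cl
Reagents that add atoms: isobutylmagnesium bromide, CC(C)C[Mg]Br
Why: Grignard 1,2-addition to the aldehyde; acetals and aryl ethers are inert at low temperature, and the new carbinol centre is removed in the next step.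

Step 4
Reactants: 4 1-[2-methoxy-6-(methoxymethoxy)-4-(tetrahydro-2H-pyran-2-yloxy)phenyl]-3-methylbutan-1-ol
Product: 5 2-{3-methoxy-5-(methoxymethoxy)-4-[(E)-3-methylbut-1-en-1-yl]phenoxy}tetrahydro-2H-pyran
Conditions: MsCl, Et3N, CH2Cl2, 0 → 40 °C
Reagents that add atoms: none
Why: Sulfonylation then E1-type elimination: the benzylic mesylate, flanked by three alkoxy donors, ionises readily and loses a proton from the only adjacent CH2 to give the conjugated alkene. The E isomer is expected because the elimination is under product-stability control and the di-ortho-substituted aryl group avoids the isopropyl group; the basic medium keeps both acetals intact.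

Step 5
Reactants: 5 2-{3-methoxy-5-(methoxymethoxy)-4-[(E)-3-methylbut-1-en-1-yl]phenoxy}tetrahydro-2H-pyran
Product: 7 1-[4-methoxy-2-(methoxymethoxy)-3-[(E)-3-methylbut-1-en-1-yl]-6-(tetrahydro-2H-pyran-2-yloxy)phenyl]ethan-1-one, via aryllithium 6 (not isolated)
Conditions: n-BuLi, THF, 0 °C; then MeC(O)N(OMe)Me, −78 → 0 °C; aq. NH4Cl
Reagents that add atoms: N-methoxy-N-methylacetamide, CC(=O)N(C)OC
Why: Directed ortho-metalation: the ring hydrogen between the two acetal oxygens is the most acidic and both acetal side arms bind lithium, whereas the other free position has only the weaker methoxy director, whose methyl group is pushed toward it by the neighbouring alkenyl group. The N-methoxy-N-methyl amide stops at the ketone through its chelated tetrahedral adduct.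

Step 6
Reactants: 7 1-[4-methoxy-2-(methoxymethoxy)-3-[(E)-3-methylbut-1-en-1-yl]-6-(tetrahydro-2H-pyran-2-yloxy)phenyl]ethan-1-one
Product: 10 7-methoxy-5-(methoxymethoxy)-6-[(E)-3-methylbut-1-en-1-yl]-4H-chromen-4-one, via THP-protected enaminone 8 (not isolated), via hydroxy enaminone 9 (not isolated)
Conditions: Me2NCH(OMe)2, toluene, 100 °C; evaporate; pyridinium p-toluenesulfonate (1.5 equiv), EtOH, 60 °C
Reagents that add atoms: N,N-dimethylformamide dimethyl acetal, COC(OC)N(C)C
Why: Condensation of the methyl ketone with the amide acetal gives the enaminone; the mild pyridinium acid in ethanol then removes the tetrahydropyranyl acetal (methoxymethyl ethers need stronger acid), and the freed phenol adds to the β-carbon and expels dimethylamine (addition–elimination, 6-endo closure). Because only one ortho oxygen is unmasked, only the 6-alkenyl chromone can form.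

Step 7
Reactants: 11 4-bromo-3-fluorophenol
Product: 12 1-bromo-2-fluoro-4-(methoxymethoxy)benzene
Conditions: MOMCl, i-Pr2NEt, CH2Cl2, 0 → 25 °C
Reagents that add atoms: chloromethyl methyl ether, COCCl
Why: O-alkylation of the phenol; the acetal withstands organomagnesium reagents and strong base and is removed with acid at the end.

Step 8
Reactants: 12 1-bromo-2-fluoro-4-(methoxymethoxy)benzene
Product: 13 [2-fluoro-4-(methoxymethoxy)phenyl]magnesium chloride
Conditions: i-PrMgCl·LiCl, THF, −15 → 0 °C; solution used at once
Reagents that add atoms: isopropylmagnesium chloride–lithium chloride complex, CC(C)[Mg]Cl.[Li+].[Cl-]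
Why: Bromine–magnesium exchange with the LiCl-activated isopropyl Grignard reagent, accelerated by the ortho-fluorine; at or below 0 °C the ortho-fluoro aryl magnesium species should not lose magnesium fluoride.

Step 9
Reactants: 14 3-hydroxy-3-methylbutan-2-one
Product: 15 2,3-bis(triethylsilyloxy)-3-methylbut-1-ene
Conditions: Et3SiOTf (2.3 equiv), Et3N, CH2Cl2, 0 → 25 °C
Reagents that add atoms: triethylsilyl trifluoromethanesulfonate, CC[Si](CC)(CC)OS(=O)(=O)C(F)(F)F
Why: The silyl triflate with amine base silylates the tertiary alcohol and converts the ketone, which can enolise only toward its methyl group, into the silyl enol ether.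

Step 10
Reactants: 15 2,3-bis(triethylsilyloxy)-3-methylbut-1-ene
Product: 16 1-bromo-3-methyl-3-(triethylsilyloxy)butan-2-one
Conditions: NBS, NaHCO3, THF, −20 → 0 °C
Reagents that add atoms: N-bromosuccinimide, O=C1CCC(=O)N1Br
Why: Electrophilic bromination of the silyl enol ether gives the monobromo ketone regiospecifically; the tertiary silyl ether is stable under these buffered conditions.

Step 11
Reactants: 10 7-methoxy-5-(methoxymethoxy)-6-[(E)-3-methylbut-1-en-1-yl]-4H-chromen-4-one, 13 [2-fluoro-4-(methoxymethoxy)phenyl]magnesium chloride, 16 1-bromo-3-methyl-3-(triethylsilyloxy)butan-2-one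
Product: 18 2-[2-fluoro-4-(methoxymethoxy)phenyl]-7-methoxy-5-(methoxymethoxy)-6-[(E)-3-methylbut-1-en-1-yl]-3-[3-methyl-2-oxo-3-(triethylsilyloxy)butyl]chroman-4-one, via chloromagnesium enolate 17 (not isolated)
Conditions: CuBr·SMe2 (0.5 equiv), THF, −78 °C, slow addition of 13 (1.5 equiv), → −40 °C; then DMPU, 16 (2.5 equiv), −78 → −10 °C; aq. NH4Cl
Reagents that add atoms: none
Why: Transmetalation of 13 gives an aryl copper species (monovalent copper) that binds the C2=C3 bond of 10, adds at C2 (trivalent copper) and reductively eliminates to form C2–C1', leaving the magnesium enolate 17, held by chelation between the C4 oxygen and the 5-O acetal. The enolate then displaces bromide from 16 at C3 by SN2, helped by DMPU, forming C3–CH2. The closest known reaction type is copper-mediated conjugate addition of Grignard reagents to chromones and other enones with trapping of the metal enolate by a carbon electrophile (tandem conjugate addition–alkylation, three-component enone coupling). No ring is closed. Two stereocentres, C2 and C3, are created; the electrophile should approach anti to the new C2 aryl group (substrate control, trans), but neither relative nor absolute configuration matters because both centres become sp2 in step 12. The step needs 1,4- over 1,2-addition, which copper and low temperature secure. It needs C-alkylation faster than ring opening of 17 by loss of the phenoxide, which is favoured by the covalent Mg–O bond, the low temperature and the high SN2 reactivity of a bromomethyl ketone whose carbonyl is shielded by the quaternary silyloxy carbon. It also needs an intact ortho-fluoro aryl nucleophile, which is kept at or below −40 °C until consumed.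

Step 12
Reactants: 18 the 2-aryl-3-(2-oxoalkyl)flavanone from step 11
Product: 19 2-[2-fluoro-4-(methoxymethoxy)phenyl]-7-methoxy-5-(methoxymethoxy)-6-[(E)-3-methylbut-1-en-1-yl]-3-[3-methyl-2-oxo-3-(triethylsilyloxy)butyl]-4H-chromen-4-one
Conditions: IBX (2-iodoxybenzoic acid), 4-methoxypyridine N-oxide, DMSO, 25 → 40 °C; Et3N during work-up
Reagents that add atoms: none
Why: IBX dehydrogenation of a ketone (single-electron oxidation of the enol bound to pentavalent iodine, then loss of the β-hydrogen), run near ambient temperature with the N-oxide ligand; it is preferred to quinone oxidants, which abstract hydride from the allylic C–H of the electron-rich styrene. Both enolisable sites lead to 19, since the isomer with the double bond exocyclic at C3 (F3 below) tautomerises to the pyranone with the amine base of the work-up, and 19 has no β-hydrogen left for a second dehydrogenation.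

Step 13
Reactants: 19 the 2'-fluoro flavone ketone from step 12
Product: 20 2-[2-fluoro-4-(methoxymethoxy)phenyl]-3-[(2R)-2-hydroxy-3-methyl-3-(triethylsilyloxy)butyl]-7-methoxy-5-(methoxymethoxy)-6-[(E)-3-methylbut-1-en-1-yl]-4H-chromen-4-one
Conditions: (S)-2-methyl-CBS-oxazaborolidine [(3aS)-1-methyl-3,3-diphenyltetrahydro-1H,3H-pyrrolo[1,2-c][1,3,2]oxazaborole] (0.5 equiv), catecholborane, toluene, −78 → −30 °C; MeOH; aq. NaOH wash
Reagents that add atoms: none
Why: Corey–Bakshi–Shibata reduction: the side-chain ketone binds the ring boron with its small flank (the CH2 group) toward the catalyst and its large flank (the quaternary silyloxy carbon) away, and hydride is delivered within the complex to the face that gives the (R)-carbinol, as with tert-alkyl methyl ketones. Catecholborane replaces BH3 so that the alkene is not hydroborated, and the pyranone carbonyl, a vinylogous ester locked s-trans, is not reduced at this temperature.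

Step 14
Reactants: 20 the (R)-alcohol triethylsilyl ether from step 13
Product: 21 3-[(2R)-2,3-dihydroxy-3-methylbutyl]-2-[2-fluoro-4-(methoxymethoxy)phenyl]-7-methoxy-5-(methoxymethoxy)-6-[(E)-3-methylbut-1-en-1-yl]-4H-chromen-4-one
Conditions: Bu4NF, THF, 0 → 25 °C
Reagents that add atoms: none
Why: Fluoride-induced cleavage of the Si–O bond; the methoxymethyl acetals, the aryl fluoride and the alkene are inert to Bu4NF at this temperature. Removing the silyl group before the base-mediated closure prevents O-to-O silyl migration onto the secondary alkoxide.

Step 15
Reactants: 21 the (R)-diol from step 14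
Product: 22 (R)-oxepine-fused flavone 5-O,4'-O-bis(methoxymethyl) ether (ring D closed between the side-chain oxygen and C2')
Conditions: KN(SiMe3)2 (2.5 equiv), THF–DMF, 0 → 60 °C
Reagents that add atoms: none
Why: Intramolecular nucleophilic aromatic substitution (addition–elimination): the fluoride is ortho to C2 of the pyranone, so the charge of the anionic σ-adduct is delocalised through C2=C3 into the C4 carbonyl, and the secondary alkoxide is held in reach for closure of the seven-membered ring. The tertiary alkoxide would have to form an eight-membered ring through a hindered oxygen, and the C–O bond of the stereocentre is not broken, so the R configuration is kept.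

Step 16
Reactants: 22 the bis(methoxymethyl) ether from step 15
Product: 23 target CNP0216454.1 with R configuration
Conditions: HCl (from AcCl), MeOH–THF, 25 → 40 °C
Reagents that add atoms: none
Why: Acid-catalysed acetal exchange with methanol removes both phenolic methoxymethyl groups, the 5-O group fastest because the freed phenol is chelated by the C4 carbonyl. Dilute acid at this temperature should leave the tertiary alcohol, the alkyl aryl ether and the alkene unchanged, and the stereocentre has no acidic or ionisable bond.

## Compound list

1 | 2,4-dihydroxy-6-methoxybenzaldehyde | COc1cc(O)cc(O)c1C=O | starting material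
2 | 2-hydroxy-6-methoxy-4-(tetrahydro-2H-pyran-2-yloxy)benzaldehyde (racemic acetal) | COc1cc(OC2CCCCO2)cc(O)c1C=O | intermediate
3 | 2-methoxy-6-(methoxymethoxy)-4-(tetrahydro-2H-pyran-2-yloxy)benzaldehyde | COc1cc(OC2CCCCO2)cc(OCOC)c1C=O | intermediate
4 | 1-[2-methoxy-6-(methoxymethoxy)-4-(tetrahydro-2H-pyran-2-yloxy)phenyl]-3-methylbutan-1-ol (diastereomer mixture) | COc1cc(OC2CCCCO2)cc(OCOC)c1C(O)CC(C)C | intermediate
5 | 2-{3-methoxy-5-(methoxymethoxy)-4-[(E)-3-methylbut-1-en-1-yl]phenoxy}tetrahydro-2H-pyran | COc1cc(OC2CCCCO2)cc(OCOC)c1/C=C/C(C)C | intermediate
6 | [4-methoxy-2-(methoxymethoxy)-3-[(E)-3-methylbut-1-en-1-yl]-6-(tetrahydro-2H-pyran-2-yloxy)phenyl]lithium | COc1cc(OC2CCCCO2)c([Li])c(OCOC)c1/C=C/C(C)C | intermediate (not isolated)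
7 | 1-[4-methoxy-2-(methoxymethoxy)-3-[(E)-3-methylbut-1-en-1-yl]-6-(tetrahydro-2H-pyran-2-yloxy)phenyl]ethan-1-one | COc1cc(OC2CCCCO2)c(C(C)=O)c(OCOC)c1/C=C/C(C)C | intermediate
8 | (E)-3-(dimethylamino)-1-[4-methoxy-2-(methoxymethoxy)-3-[(E)-3-methylbut-1-en-1-yl]-6-(tetrahydro-2H-pyran-2-yloxy)phenyl]prop-2-en-1-one | COc1cc(OC2CCCCO2)c(C(=O)/C=C/N(C)C)c(OCOC)c1/C=C/C(C)C | intermediate (not isolated)
9 | (E)-3-(dimethylamino)-1-[6-hydroxy-4-methoxy-2-(methoxymethoxy)-3-[(E)-3-methylbut-1-en-1-yl]phenyl]prop-2-en-1-one | COc1cc(O)c(C(=O)/C=C/N(C)C)c(OCOC)c1/C=C/C(C)C | intermediate (not isolated)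
10 | 7-methoxy-5-(methoxymethoxy)-6-[(E)-3-methylbut-1-en-1-yl]-4H-chromen-4-one | COc1cc2occc(=O)c2c(OCOC)c1/C=C/C(C)C | intermediate
11 | 4-bromo-3-fluorophenol | Oc1ccc(Br)c(F)c1 | starting material
12 | 1-bromo-2-fluoro-4-(methoxymethoxy)benzene | COCOc1ccc(Br)c(F)c1 | intermediate
13 | [2-fluoro-4-(methoxymethoxy)phenyl]magnesium chloride (THF solution containing LiCl) | COCOc1ccc([Mg]Cl)c(F)c1 | intermediate
14 | 3-hydroxy-3-methylbutan-2-one | CC(=O)C(C)(C)O | starting material
15 | 2,3-bis(triethylsilyloxy)-3-methylbut-1-ene | C=C(O[Si](CC)(CC)CC)C(C)(C)O[Si](CC)(CC)CC | intermediate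
16 | 1-bromo-3-methyl-3-(triethylsilyloxy)butan-2-one | CC(C)(O[Si](CC)(CC)CC)C(=O)CBr | intermediate
17 | chloromagnesium 2-[2-fluoro-4-(methoxymethoxy)phenyl]-7-methoxy-5-(methoxymethoxy)-6-[(E)-3-methylbut-1-en-1-yl]-2H-chromen-4-olate (racemic) | COc1cc2OC(c3ccc(OCOC)cc3F)C=C(O[Mg]Cl)c2c(OCOC)c1/C=C/C(C)C | intermediate (not isolated)
18 | 2-[2-fluoro-4-(methoxymethoxy)phenyl]-7-methoxy-5-(methoxymethoxy)-6-[(E)-3-methylbut-1-en-1-yl]-3-[3-methyl-2-oxo-3-(triethylsilyloxy)butyl]chroman-4-one (C2/C3 diastereomers, racemic) | COc1cc2OC(c3ccc(OCOC)cc3F)C(CC(=O)C(C)(C)O[Si](CC)(CC)CC)C(=O)c2c(OCOC)c1/C=C/C(C)C | intermediate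
19 | 2-[2-fluoro-4-(methoxymethoxy)phenyl]-7-methoxy-5-(methoxymethoxy)-6-[(E)-3-methylbut-1-en-1-yl]-3-[3-methyl-2-oxo-3-(triethylsilyloxy)butyl]-4H-chromen-4-one | COc1cc2oc(-c3ccc(OCOC)cc3F)c(CC(=O)C(C)(C)O[Si](CC)(CC)CC)c(=O)c2c(OCOC)c1/C=C/C(C)C | intermediate
20 | 2-[2-fluoro-4-(methoxymethoxy)phenyl]-3-[(2R)-2-hydroxy-3-methyl-3-(triethylsilyloxy)butyl]-7-methoxy-5-(methoxymethoxy)-6-[(E)-3-methylbut-1-en-1-yl]-4H-chromen-4-one | COc1cc2oc(-c3ccc(OCOC)cc3F)c(C[C@@H](O)C(C)(C)O[Si](CC)(CC)CC)c(=O)c2c(OCOC)c1/C=C/C(C)C | intermediate
21 | 3-[(2R)-2,3-dihydroxy-3-methylbutyl]-2-[2-fluoro-4-(methoxymethoxy)phenyl]-7-methoxy-5-(methoxymethoxy)-6-[(E)-3-methylbut-1-en-1-yl]-4H-chromen-4-one | COc1cc2oc(-c3ccc(OCOC)cc3F)c(C[C@@H](O)C(C)(C)O)c(=O)c2c(OCOC)c1/C=C/C(C)C | intermediate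
22 | (R)-oxepine-fused flavone, 5-O and 4'-O as methoxymethyl ethers: 7-methoxy-6-[(E)-3-methylbut-1-en-1-yl]flavone bridged from C3 through CH2–CH[C(CH3)2OH]–O to C2' | COc1cc2oc3c(c(=O)c2c(OCOC)c1/C=C/C(C)C)C[C@H](C(C)(C)O)Oc1cc(OCOC)ccc1-3 | intermediate
23 | target CNP0216454.1: (R)-5,4'-dihydroxy-7-methoxy-6-[(E)-3-methylbut-1-en-1-yl]flavone bridged from C3 through CH2–CH[C(CH3)2OH]–O to C2' (ring D) | COc1cc2oc3c(c(=O)c2c(O)c1/C=C/C(C)C)C[C@H](C(C)(C)O)Oc1cc(O)ccc1-3 | target

## Step count and least certain steps

Total step count: 16. Longest linear sequence: 12 steps (steps 1 to 6, then 11 to 16, from 1). Steps 7–8 and 9–10 are two-step side branches that converge in step 11.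

**Step 11 (key step).** Most likely to go wrong: slow conjugate addition, because the 5,7-dioxygenated chromone is a weak acceptor; ring opening of the enolate by β-elimination of the ring phenoxide before it is alkylated; proton transfer from, or carbonyl attack on, the bromo ketone instead of SN2; and loss of magnesium fluoride from the aryl reagent if the temperature rises.
Fallback: it separates the two bond formations and avoids a free enolate, setting out from 10. Addition of the aryl cuprate from 13 and CuBr·SMe2 in the presence of Me3SiCl (THF, −78 °C), which accelerates addition to unreactive enones and traps the adduct at once, should give the trimethylsilyl enol ether F1 after a basic work-up. F1 and 16 are then joined under visible-light photoredox catalysis (fac-Ir(ppy)3, 2,6-lutidine, MeCN, blue light), a known route from silyl enol ethers and α-bromo ketones to 1,4-diketones. The α-keto radical from 16 adds to C3, the α-silyloxy radical is oxidised and loses silicon, and the route is rejoined at 18.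

**Step 12.** Most likely to go wrong: oxidation at the electron-rich styrene competing with the slow enolisation of the hindered C3–H, or loss of the peri acetal through the acidity of the iodine reagent.
Fallback (from 18, back at 19): LiN(SiMe3)2 (THF, −78 °C) removes the most accessible α-proton, that of the side-chain CH2, and PhSeBr gives the α-phenylselanyl ketone F2. H2O2 with pyridine (CH2Cl2, 0 °C) oxidises selenium, and syn-elimination toward C3–H gives the exocyclic enedione F3. Catalytic 1,8-diazabicyclo[5.4.0]undec-7-ene then moves the double bond into the ring and gives 19.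

**Step 15.** Most likely to go wrong: substitution too slow because the fluoride is activated only through the pyranone, so that base-induced degradation of the pyranone overtakes ring closure.
Fallback (from 10 and 16, back at 22): the arene needs no activation if the ether is made by palladium catalysis. 4-Bromo-3-chlorophenol F4 is protected and metalated as in steps 7 and 8, giving its methoxymethyl ether F5 and the aryl magnesium chloride F6 (exchange is selective for bromine). The key step with 10 and 16 gives the 2'-chloro flavanone F7. Steps 12, 13 and 14 then give the 2'-chloro flavone F8, the (R)-alcohol F9 and the diol F10. Intramolecular C–O coupling of the aryl chloride with the secondary alcohol (Pd(OAc)2, 2-di-tert-butylphosphino-2',4',6'-triisopropylbiphenyl, Cs2CO3, toluene, 90 °C) closes ring D and rejoins the route at 22.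

**Step 5.** Most likely to go wrong: proton transfer from the acetamide to the hindered, doubly ortho-substituted aryllithium, which returns 5 instead of the ketone.
Fallback (from 5 through 6, back at 7): the same aryllithium 6 is quenched with acetaldehyde, which has no comparably slow acyl-transfer step, to give the secondary benzylic alcohol F11. Oxidation of this electron-rich benzylic alcohol with activated MnO2 (CH2Cl2, 25 °C) gives 7.

## Further compounds

F1 | step 11 | {2-[2-fluoro-4-(methoxymethoxy)phenyl]-7-methoxy-5-(methoxymethoxy)-6-[(E)-3-methylbut-1-en-1-yl]-2H-chromen-4-yl}oxy(trimethyl)silane (racemic) | COc1cc2OC(c3ccc(OCOC)cc3F)C=C(O[Si](C)(C)C)c2c(OCOC)c1/C=C/C(C)C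
F2 | step 12 | 2-[2-fluoro-4-(methoxymethoxy)phenyl]-7-methoxy-5-(methoxymethoxy)-6-[(E)-3-methylbut-1-en-1-yl]-3-[3-methyl-2-oxo-1-(phenylselanyl)-3-(triethylsilyloxy)butyl]chroman-4-one (diastereomer mixture) | COc1cc2OC(c3ccc(OCOC)cc3F)C(C([Se]c3ccccc3)C(=O)C(C)(C)O[Si](CC)(CC)CC)C(=O)c2c(OCOC)c1/C=C/C(C)C
F3 | step 12 | 2-[2-fluoro-4-(methoxymethoxy)phenyl]-7-methoxy-5-(methoxymethoxy)-6-[(E)-3-methylbut-1-en-1-yl]-3-[3-methyl-2-oxo-3-(triethylsilyloxy)butylidene]chroman-4-one (exocyclic alkene geometry not defined) | COc1cc2OC(c3ccc(OCOC)cc3F)C(=CC(=O)C(C)(C)O[Si](CC)(CC)CC)C(=O)c2c(OCOC)c1/C=C/C(C)C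
F4 | step 15 | 4-bromo-3-chlorophenol | Oc1ccc(Br)c(Cl)c1
F5 | step 15 | 1-bromo-2-chloro-4-(methoxymethoxy)benzene | COCOc1ccc(Br)c(Cl)c1
F6 | step 15 | [2-chloro-4-(methoxymethoxy)phenyl]magnesium chloride (THF solution containing LiCl) | COCOc1ccc([Mg]Cl)c(Cl)c1
F7 | step 15 | 2-[2-chloro-4-(methoxymethoxy)phenyl]-7-methoxy-5-(methoxymethoxy)-6-[(E)-3-methylbut-1-en-1-yl]-3-[3-methyl-2-oxo-3-(triethylsilyloxy)butyl]chroman-4-one | COc1cc2OC(c3ccc(OCOC)cc3Cl)C(CC(=O)C(C)(C)O[Si](CC)(CC)CC)C(=O)c2c(OCOC)c1/C=C/C(C)C
F8 | step 15 | 2-[2-chloro-4-(methoxymethoxy)phenyl]-7-methoxy-5-(methoxymethoxy)-6-[(E)-3-methylbut-1-en-1-yl]-3-[3-methyl-2-oxo-3-(triethylsilyloxy)butyl]-4H-chromen-4-one | COc1cc2oc(-c3ccc(OCOC)cc3Cl)c(CC(=O)C(C)(C)O[Si](CC)(CC)CC)c(=O)c2c(OCOC)c1/C=C/C(C)C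
F9 | step 15 | 2-[2-chloro-4-(methoxymethoxy)phenyl]-3-[(2R)-2-hydroxy-3-methyl-3-(triethylsilyloxy)butyl]-7-methoxy-5-(methoxymethoxy)-6-[(E)-3-methylbut-1-en-1-yl]-4H-chromen-4-one | COc1cc2oc(-c3ccc(OCOC)cc3Cl)c(C[C@@H](O)C(C)(C)O[Si](CC)(CC)CC)c(=O)c2c(OCOC)c1/C=C/C(C)C
F10 | step 15 | 2-[2-chloro-4-(methoxymethoxy)phenyl]-3-[(2R)-2,3-dihydroxy-3-methylbutyl]-7-methoxy-5-(methoxymethoxy)-6-[(E)-3-methylbut-1-en-1-yl]-4H-chromen-4-one | COc1cc2oc(-c3ccc(OCOC)cc3Cl)c(C[C@@H](O)C(C)(C)O)c(=O)c2c(OCOC)c1/C=C/C(C)C
F11 | step 5 | 1-[4-methoxy-2-(methoxymethoxy)-3-[(E)-3-methylbut-1-en-1-yl]-6-(tetrahydro-2H-pyran-2-yloxy)phenyl]ethan-1-ol (diastereomer mixture) | COc1cc(OC2CCCCO2)c(C(C)O)c(OCOC)c1/C=C/C(C)C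
A1 | alternative 1 | R-configured benzoxepine-fused 4-pyranone (rings B, D and C) with a diazoacetyl group on the pyranone carbon next to O1, 4'-O and tertiary O as methoxymethyl ethers | [N-]=[N+]=CC(=O)c1cc(=O)c2c(o1)-c1ccc(OCOC)cc1O[C@@H](C(C)(C)OCOC)C2
A2 | alternative 1 | (E)-1-methoxy-5-methylhex-3-en-1-yne | COC#C/C=C/C(C)C
A3 | alternative 1 | target as its 4'-O and tertiary-O bis(methoxymethyl) ether, 5-OH free | COc1cc2oc3c(c(=O)c2c(O)c1/C=C/C(C)C)C[C@H](C(C)(C)OCOC)Oc1cc(OCOC)ccc1-3
A4 | alternative 2 | (4R)-4-[2-bromo-5-(methoxymethoxy)phenoxy]-5-hydroxy-1-[6-hydroxy-4-methoxy-2-(methoxymethoxy)-3-[(E)-3-methylbut-1-en-1-yl]phenyl]-5-methylhexan-1-one | COc1cc(O)c(C(=O)CC[C@H](C(C)(C)O)Oc2cc(OCOC)ccc2Br)c(OCOC)c1/C=C/C(C)C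
A5 | alternative 2 | benzoxepine-fused cyclic 1,3-diketone with free C8a hydroxyl (ring D closed, R) | COc1cc(O)c(C(=O)C2C[C@H](C(C)(C)O)Oc3cc(OCOC)ccc3C2=O)c(OCOC)c1/C=C/C(C)C
A6 | alternative 3 | 5-methoxy-3-(methoxymethoxy)-4-[(E)-3-methylbut-1-en-1-yl]-2-(trimethylsilyl)phenyl trifluoromethanesulfonate | COc1cc(OS(=O)(=O)C(F)(F)F)c([Si](C)(C)C)c(OCOC)c1/C=C/C(C)C
A7 | alternative 3 | (2R)-5-chloro-8-(methoxymethoxy)-2-[2-(methoxymethoxy)propan-2-yl]-2,3-dihydro-1-benzoxepine-4-carboxylic acid | OC(=O)C1=C(Cl)c2ccc(OCOC)cc2O[C@@H](C(C)(C)OCOC)C1
A8 | alternative 3 | target as its tris(methoxymethyl) ether | COc1cc2oc3c(c(=O)c2c(OCOC)c1/C=C/C(C)C)C[C@H](C(C)(C)OCOC)Oc1cc(OCOC)ccc1-3
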